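**Retrosynthetic overview**

1. The target has a twofold axis through the central C–C single bond of the (E,E)-diene. That bond is cut last, giving two identical (E)-2-iodovinyl cyclohexenols (reductive homocoupling).
2. In each half the iodovinyl carbon goes back to a ring formyl group and the carbinol to a ring ketone. The cyclohexene is then cut at its C=C bond (olefinic CH / carbon bearing the linker) and at its CH2–CH2 bond, giving acrolein and an acyclic formyl β-keto ester (domino Michael/aldol condensation).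
3. Enabling feature: in each cyclohexene ring the olefinic CH and the carbinol carbon both sit on the quaternary ring carbon, and the ring C=C is conjugated to the first linker carbon. At the carbonyl level this is a non-enolisable 2,2-disubstituted 3-oxo-aldehyde with one acidic CH2 (donor) and one formyl carbon (acceptor), the complement of acrolein, and only a six-membered closure is possible.
4. The acyclic partner comes from geraniol: Sharpless epoxidation plus an aluminium-promoted 1,2-shift set the quaternary centre, a Shi epoxidation sets the side-chain oxirane, allyl acetate supplies the activated CH2, and a CBS reduction sets the carbinol once the ring exists.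
5. Ring order: temporary 2,3-oxirane (step 1, consumed in step 3), side-chain oxirane (step 5), cyclohexene (step 8). The dimerisation (step 12) doubles both.

Key step: step 8

Remark: the two halves are homotopic, so every compound up to 18 is a monomer and the last step joins two molecules of 18.

**Step 1**
Reactants: 1 geraniol
Product: 2 (2S,3S)-2,3-epoxygeraniol
Conditions: Ti(OiPr)4 (5 mol %), L-(+)-diethyl tartrate (6 mol %), tBuOOH, 4 Å MS, CH2Cl2, −20 °C
Reagents that add atoms: tert-butyl hydroperoxide, CC(C)(C)OO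
Why: Sharpless asymmetric epoxidation, in which the L-(+)-tartrate–titanium complex binds the allylic alcohol and delivers oxygen to the face that gives the (2S,3S)-oxirane, leaving the remote trisubstituted olefin untouched.

**Step 2**
Reactants: 2 (2S,3S)-2,3-epoxygeraniol
Product: 3 tert-butyl(dimethyl)silyl ether of 2
Conditions: TBSCl, imidazole, DMF, 0 °C → rt
Reagents that add atoms: tert-butyl(chloro)dimethylsilane, CC(C)(C)[Si](C)(C)Cl
Why: Standard silylation of a primary alcohol; the silyloxymethyl group is the migrating group needed in step 3.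

**Step 3**
Reactants: 3 tert-butyl(dimethyl)silyl ether of (2S,3S)-2,3-epoxygeraniol
Product: 4 (2S)-2-({[tert-butyl(dimethyl)silyl]oxy}methyl)-2,6-dimethylhept-5-enal
Conditions: MeAl(OAr)2 (Ar = 4-bromo-2,6-di-tert-butylphenyl; 20 mol %), CH2Cl2, −78 → −20 °C
Reagents that add atoms: none
Why: Semipinacol-type rearrangement of an epoxy silyl ether, in which the aluminium Lewis acid opens the oxirane at the tertiary carbon and the silyloxymethyl group migrates anti to the breaking C–O bond, so the oxirane configuration should be transferred with inversion into the (S)-quaternary centre.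

**Step 4**
Reactants: 4 (2S)-2-({[tert-butyl(dimethyl)silyl]oxy}methyl)-2,6-dimethylhept-5-enal, 5 allyl acetate
Product: 7 allyl (3RS,4S)-4-({[tert-butyl(dimethyl)silyl]oxy}methyl)-3-hydroxy-4,8-dimethylnon-7-enoate, via lithium enolate of allyl acetate 6 (not isolated)
Conditions: LiN(iPr)2, THF, −78 °C; then 4, −78 °C; aq. NH4Cl
Reagents that add atoms: none
Why: Acetate aldol addition of a lithium ester enolate to a non-enolisable aldehyde; the new carbinol centre is uncontrolled on purpose because step 7 oxidises it to the ketone.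

**Step 5**
Reactants: 7 allyl (3RS,4S)-4-({[tert-butyl(dimethyl)silyl]oxy}methyl)-3-hydroxy-4,8-dimethylnon-7-enoate
Product: 8 allyl (3RS,4S)-4-({[tert-butyl(dimethyl)silyl]oxy}methyl)-6-[(2R)-3,3-dimethyloxiran-2-yl]-3-hydroxy-4-methylhexanoate
Conditions: D-fructose-derived Shi ketone (30 mol %), KHSO5 (as Oxone), K2CO3, Bu4NHSO4, MeCN–CH2(OMe)2 / aq. Na2B4O7 buffer, 0 °C
Reagents that add atoms: potassium peroxymonosulfate, [K+].[O-]S(=O)(=O)OO
Why: Shi epoxidation, in which the chiral dioxirane should attack the electron-rich trisubstituted olefin through the spiro transition state that gives the (R)-oxirane, while the electron-poor terminal allyl ester olefin stays intact.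

**Step 6**
Reactants: 8 allyl (3RS,4S)-4-({[tert-butyl(dimethyl)silyl]oxy}methyl)-6-[(2R)-3,3-dimethyloxiran-2-yl]-3-hydroxy-4-methylhexanoate
Product: 9 allyl (3RS,4S)-6-[(2R)-3,3-dimethyloxiran-2-yl]-3-hydroxy-4-(hydroxymethyl)-4-methylhexanoate
Conditions: Bu4NF, AcOH (1:1), THF, 0 °C → rt; crude diol used at once
Reagents that add atoms: none
Why: Fluoride-mediated desilylation, buffered with acetic acid so that neither the oxirane nor the allyl ester (lactonisation) should be attacked by a free alkoxide.

**Step 7**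
Reactants: 9 allyl (3RS,4S)-6-[(2R)-3,3-dimethyloxiran-2-yl]-3-hydroxy-4-(hydroxymethyl)-4-methylhexanoate
Product: 10 allyl (4S)-6-[(2R)-3,3-dimethyloxiran-2-yl]-4-formyl-4-methyl-3-oxohexanoate
Conditions: Dess–Martin periodinane (3 equiv), NaHCO3, CH2Cl2, 0 °C → rt
Reagents that add atoms: none
Why: Double Dess–Martin oxidation converts both epimers of the β-hydroxy ester into one β-keto ester and the neopentyl alcohol into the aldehyde under buffered, non-nucleophilic conditions that should spare the oxirane and the retro-Claisen-prone formyl ketone.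

**Step 8**
Reactants: 10 allyl (4S)-6-[(2R)-3,3-dimethyloxiran-2-yl]-4-formyl-4-methyl-3-oxohexanoate, 11 acrolein
Product: 14 allyl (1RS,5S)-5-{2-[(2R)-3,3-dimethyloxiran-2-yl]ethyl}-3-formyl-5-methyl-6-oxocyclohex-3-ene-1-carboxylate, via Michael adduct 12 (not isolated), via aldol adduct 13 (not isolated)
Conditions: acrolein (1.05 equiv, slow addition), (S)-α,α-diphenylprolinol trimethylsilyl ether (20 mol %; either enantiomer serves), PhCO2H (20 mol %), toluene, 0 °C → rt, then 4 Å MS, 40 °C
Reagents that add atoms: none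
Why: The amine turns acrolein into an iminium ion, the acidic CH2 between the ketone and ester carbonyls of 10 adds to its β-carbon (Michael addition, new CH2–CH2 bond, 12), and the freed aldehyde becomes an enamine whose α-carbon attacks the non-enolisable formyl carbon (13) before E1cB loss of water gives the conjugated enal (new ring C=C). The closest known reaction type is the secondary-amine-catalysed domino carba-Michael/intramolecular aldol condensation of 1,3-dicarbonyl-tethered aldehydes with enals, a formal [4+2] route to cyclohexene carbaldehydes. The cyclohexene is the only ring closed, in a polar 6-(enolexo)-exo-trig mode. No new stereocentre survives: the carbinol and α-carbons of 13 are erased by dehydration, the ester-bearing carbon is an epimerising mixture removed in step 9, and the quaternary centre has no α-hydrogen and stays (S), so all diastereomers of 12 and 13 should converge on 14. The step needs chemoselectivity among three carbonyl groups and 1,4- over 1,2-addition to acrolein. The first is secured by the substrate, since every other enol/carbonyl pairing would close a four-membered ring, and the second by the hindered catalyst and the slow addition of one equivalent of acrolein, which should also suppress a second Michael addition.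

**Step 9**
Reactants: 14 allyl (1RS,5S)-5-{2-[(2R)-3,3-dimethyloxiran-2-yl]ethyl}-3-formyl-5-methyl-6-oxocyclohex-3-ene-1-carboxylate
Product: 16 (3S)-3-{2-[(2R)-3,3-dimethyloxiran-2-yl]ethyl}-3-methyl-4-oxocyclohex-1-ene-1-carbaldehyde, via β-keto acid 15 (not isolated)
Conditions: Pd(OAc)2 (5 mol %), PPh3 (20 mol %), HCO2H, Et3N, THF, rt
Reagents that add atoms: none
Why: Tsuji–Trost-type deallylation, in which zerovalent palladium ionises the allyl ester, formate reduces the allyl ligand to propene (outcompeting C-allylation), and the β-keto acid loses CO2 at room temperature, removing the activating group without touching the oxirane or the quaternary centre.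

**Step 10**
Reactants: 16 (3S)-3-{2-[(2R)-3,3-dimethyloxiran-2-yl]ethyl}-3-methyl-4-oxocyclohex-1-ene-1-carbaldehyde
Product: 17 (2S)-2-{2-[(2R)-3,3-dimethyloxiran-2-yl]ethyl}-4-[(E)-2-iodoethenyl]-2-methylcyclohex-3-en-1-one
Conditions: CrCl2 (6 equiv), CHI3 (2 equiv), THF–1,4-dioxane, 0 °C → rt, dark
Reagents that add atoms: iodoform, IC(I)I
Why: Takai olefination, in which the geminal dichromium reagent adds to the aldehyde and eliminates to the (E)-iodoalkene, while the hindered α-quaternary ketone should not react.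

**Step 11**
Reactants: 17 (2S)-2-{2-[(2R)-3,3-dimethyloxiran-2-yl]ethyl}-4-[(E)-2-iodoethenyl]-2-methylcyclohex-3-en-1-one
Product: 18 (1R,2S)-2-{2-[(2R)-3,3-dimethyloxiran-2-yl]ethyl}-4-[(E)-2-iodoethenyl]-2-methylcyclohex-3-en-1-ol
Conditions: (S)-2-methyl-CBS-oxazaborolidine (0.5 equiv), catecholborane, toluene, −78 → −40 °C; aq. NaHCO3 work-up
Reagents that add atoms: none
Why: Corey–Bakshi–Shibata reduction, in which the (S)-catalyst differentiates the quaternary flank (large) from the ring CH2 flank (small) and should deliver hydride to give the (R)-carbinol (hydroxyl cis to the oxiranylethyl chain), by catalyst control rather than the weak methyl-versus-chain bias of the substrate.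

**Step 12**
Reactants: 18 (1R,2S)-2-{2-[(2R)-3,3-dimethyloxiran-2-yl]ethyl}-4-[(E)-2-iodoethenyl]-2-methylcyclohex-3-en-1-ol (two molecules)
Product: 20 (1R,1'R,2S,2'S)-4,4'-[(1E,3E)-buta-1,3-diene-1,4-diyl]bis(2-{2-[(2R)-3,3-dimethyloxiran-2-yl]ethyl}-2-methylcyclohex-3-en-1-ol), via alkenylstannane 19 (not isolated)
Conditions: Pd(PPh3)4 (10 mol %), Me3SnSnMe3 (0.5 equiv), CuI (20 mol %), degassed DMF, 50 °C, dark
Reagents that add atoms: none
Why: One-pot stannylation/Stille homocoupling, in which zerovalent palladium inserts into the C–I bond, half of the iodide is converted by the ditin into stannane 19, and 19 couples with the remaining 18 with retention at both olefins, so the (E,E)-diene and the twofold symmetry should arise together under neutral conditions tolerated by the oxiranes and free hydroxyl groups.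

**Compound list**

1 | geraniol, (2E)-3,7-dimethylocta-2,6-dien-1-ol | CC(C)=CCC/C(C)=C/CO | starting material
2 | (2S,3S)-2,3-epoxygeraniol, [(2S,3S)-3-methyl-3-(4-methylpent-3-en-1-yl)oxiran-2-yl]methanol | OC[C@@H]1O[C@@]1(C)CCC=C(C)C | intermediate
3 | tert-butyl(dimethyl){[(2S,3S)-3-methyl-3-(4-methylpent-3-en-1-yl)oxiran-2-yl]methoxy}silane | CC(C)(C)[Si](C)(C)OC[C@@H]1O[C@@]1(C)CCC=C(C)C | intermediate
4 | (2S)-2-({[tert-butyl(dimethyl)silyl]oxy}methyl)-2,6-dimethylhept-5-enal | O=C[C@](C)(CO[Si](C)(C)C(C)(C)C)CCC=C(C)C | intermediate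
5 | allyl acetate (prop-2-en-1-yl acetate) | CC(=O)OCC=C | starting material
6 | lithium enolate of allyl acetate | C=C(O[Li])OCC=C | intermediate
7 | allyl (3RS,4S)-4-({[tert-butyl(dimethyl)silyl]oxy}methyl)-3-hydroxy-4,8-dimethylnon-7-enoate | C=CCOC(=O)CC(O)[C@](C)(CO[Si](C)(C)C(C)(C)C)CCC=C(C)C | intermediate
8 | allyl (3RS,4S)-4-({[tert-butyl(dimethyl)silyl]oxy}methyl)-6-[(2R)-3,3-dimethyloxiran-2-yl]-3-hydroxy-4-methylhexanoate | C=CCOC(=O)CC(O)[C@](C)(CO[Si](C)(C)C(C)(C)C)CC[C@H]1OC1(C)C | intermediate
9 | allyl (3RS,4S)-6-[(2R)-3,3-dimethyloxiran-2-yl]-3-hydroxy-4-(hydroxymethyl)-4-methylhexanoate | C=CCOC(=O)CC(O)[C@](C)(CO)CC[C@H]1OC1(C)C | intermediate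
10 | allyl (4S)-6-[(2R)-3,3-dimethyloxiran-2-yl]-4-formyl-4-methyl-3-oxohexanoate | C=CCOC(=O)CC(=O)[C@](C)(C=O)CC[C@H]1OC1(C)C | intermediate
11 | acrolein (prop-2-enal) | C=CC=O | starting material
12 | allyl (4S)-6-[(2R)-3,3-dimethyloxiran-2-yl]-4-formyl-4-methyl-3-oxo-2-(3-oxopropyl)hexanoate (epimers at the ester-bearing carbon) | C=CCOC(=O)C(CCC=O)C(=O)[C@](C)(C=O)CC[C@H]1OC1(C)C | intermediate
13 | allyl (5S)-5-{2-[(2R)-3,3-dimethyloxiran-2-yl]ethyl}-3-formyl-4-hydroxy-5-methyl-6-oxocyclohexane-1-carboxylate (diastereomer mixture) | CC1(C)O[C@@H]1CC[C@@]1(C)C(O)C(C=O)CC(C(=O)OCC=C)C1=O | intermediate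
14 | allyl (1RS,5S)-5-{2-[(2R)-3,3-dimethyloxiran-2-yl]ethyl}-3-formyl-5-methyl-6-oxocyclohex-3-ene-1-carboxylate | CC1(C)O[C@@H]1CC[C@@]1(C)C=C(C=O)CC(C(=O)OCC=C)C1=O | intermediate
15 | (1RS,5S)-5-{2-[(2R)-3,3-dimethyloxiran-2-yl]ethyl}-3-formyl-5-methyl-6-oxocyclohex-3-ene-1-carboxylic acid | CC1(C)O[C@@H]1CC[C@@]1(C)C=C(C=O)CC(C(=O)O)C1=O | intermediate
16 | (3S)-3-{2-[(2R)-3,3-dimethyloxiran-2-yl]ethyl}-3-methyl-4-oxocyclohex-1-ene-1-carbaldehyde | CC1(C)O[C@@H]1CC[C@@]1(C)C=C(C=O)CCC1=O | intermediate
17 | (2S)-2-{2-[(2R)-3,3-dimethyloxiran-2-yl]ethyl}-4-[(E)-2-iodoethenyl]-2-methylcyclohex-3-en-1-one | CC1(C)O[C@@H]1CC[C@@]1(C)C=C(/C=C/I)CCC1=O | intermediate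
18 | (1R,2S)-2-{2-[(2R)-3,3-dimethyloxiran-2-yl]ethyl}-4-[(E)-2-iodoethenyl]-2-methylcyclohex-3-en-1-ol | CC1(C)O[C@@H]1CC[C@@]1(C)C=C(/C=C/I)CC[C@H]1O | intermediate
19 | (1R,2S)-2-{2-[(2R)-3,3-dimethyloxiran-2-yl]ethyl}-2-methyl-4-[(E)-2-(trimethylstannyl)ethenyl]cyclohex-3-en-1-ol | CC1(C)O[C@@H]1CC[C@@]1(C)C=C(/C=C/[Sn](C)(C)C)CC[C@H]1O | intermediate
20 | (1R,1'R,2S,2'S)-4,4'-[(1E,3E)-buta-1,3-diene-1,4-diyl]bis(2-{2-[(2R)-3,3-dimethyloxiran-2-yl]ethyl}-2-methylcyclohex-3-en-1-ol) | CC1(C)O[C@@H]1CC[C@@]1(C)C=C(/C=C/C=C/C2=C[C@](C)(CC[C@H]3OC3(C)C)[C@H](O)CC2)CC[C@H]1O | target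

**Step count**

Total steps: 12. Longest linear sequence: 12 steps (geraniol to the target).

**Steps most likely to fail**

1. Step 8. What may go wrong: amine- or water-induced retro-Claisen loss of the formyl group from the α,α-disubstituted β-keto aldehyde before ring closure, a second conjugate addition of the mono-adduct to acrolein, or stalling at the aldol stage. Fallback (the CH2–CH2 bond by alkylation and the ring C=C by metathesis, in separate operations), setting out from 10: K2CO3-mediated C-alkylation in acetone with 2-(bromomethyl)allyl tert-butyldimethylsilyl ether (C=C(CBr)CO[Si](C)(C)C(C)(C)C) should give allyl (4S)-2-[2-({[tert-butyl(dimethyl)silyl]oxy}methyl)prop-2-en-1-yl]-6-[(2R)-3,3-dimethyloxiran-2-yl]-4-formyl-4-methyl-3-oxohexanoate F1. Deallylation–decarboxylation under the conditions of step 9 should give (2S)-6-({[tert-butyl(dimethyl)silyl]oxy}methyl)-2-{2-[(2R)-3,3-dimethyloxiran-2-yl]ethyl}-2-methyl-3-oxohept-6-enal F2. Wittig methylenation of the formyl group (Ph3P=CH2, THF, −78 °C; the hindered ketone is expected to react far more slowly) should give (3S)-7-({[tert-butyl(dimethyl)silyl]oxy}methyl)-3-{2-[(2R)-3,3-dimethyloxiran-2-yl]ethyl}-3-methylocta-1,7-dien-4-one F3. Ring-closing metathesis with the second-generation Grubbs catalyst RuCl2(=CHPh)(PCy3)(H2IMes) in CH2Cl2 at 40 °C should close the ring to (2S)-4-({[tert-butyl(dimethyl)silyl]oxy}methyl)-2-{2-[(2R)-3,3-dimethyloxiran-2-yl]ethyl}-2-methylcyclohex-3-en-1-one F4. Bu4NF/AcOH should free (2S)-2-{2-[(2R)-3,3-dimethyloxiran-2-yl]ethyl}-4-(hydroxymethyl)-2-methylcyclohex-3-en-1-one F5. MnO2 in CH2Cl2 should then oxidise the allylic alcohol to the enal, which is 16, where the route is rejoined.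

2. Step 12. What may go wrong: incomplete stannylation or protodestannylation that leaves monomer, palladium-induced E/Z isomerisation, and light- or oxygen-induced degradation of the tetraene during a slow coupling. Fallback (cross-coupling of two differentiated halves instead of a homocoupling), setting out from 18: Miyaura borylation of part of the material (PdCl2(dppf), bis(pinacolato)diboron, KOAc, DMSO, 60 °C) should give (1R,2S)-2-{2-[(2R)-3,3-dimethyloxiran-2-yl]ethyl}-2-methyl-4-[(E)-2-(4,4,5,5-tetramethyl-1,3,2-dioxaborolan-2-yl)ethenyl]cyclohex-3-en-1-ol F6. Suzuki–Miyaura coupling of F6 with a second equivalent of 18 (Pd(PPh3)4, aq. K3PO4, THF, rt, dark) should then give 20 directly.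

3. Step 6. What may go wrong: attack of the liberated primary hydroxyl group on the allyl ester (δ-lactonisation with loss of allyl alcohol) before the diol can be oxidised. Fallback (the redox and deprotection order is changed so that the ester is already part of an enolisable, less electrophilic β-keto ester when the alcohol is freed), setting out from 8: Dess–Martin oxidation (NaHCO3, CH2Cl2) of the secondary alcohol should give allyl (4S)-4-({[tert-butyl(dimethyl)silyl]oxy}methyl)-6-[(2R)-3,3-dimethyloxiran-2-yl]-4-methyl-3-oxohexanoate F7. Bu4NF/AcOH should give allyl (4S)-6-[(2R)-3,3-dimethyloxiran-2-yl]-4-(hydroxymethyl)-4-methyl-3-oxohexanoate F8. A second Dess–Martin oxidation should then give 10, where the route is rejoined.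

**Further compounds**

F1 | step 8 | allyl (4S)-2-[2-({[tert-butyl(dimethyl)silyl]oxy}methyl)prop-2-en-1-yl]-6-[(2R)-3,3-dimethyloxiran-2-yl]-4-formyl-4-methyl-3-oxohexanoate | C=CCOC(=O)C(CC(=C)CO[Si](C)(C)C(C)(C)C)C(=O)[C@](C)(C=O)CC[C@H]1OC1(C)C
F2 | step 8 | (2S)-6-({[tert-butyl(dimethyl)silyl]oxy}methyl)-2-{2-[(2R)-3,3-dimethyloxiran-2-yl]ethyl}-2-methyl-3-oxohept-6-enal | C=C(CO[Si](C)(C)C(C)(C)C)CCC(=O)[C@](C)(C=O)CC[C@H]1OC1(C)C
F3 | step 8 | (3S)-7-({[tert-butyl(dimethyl)silyl]oxy}methyl)-3-{2-[(2R)-3,3-dimethyloxiran-2-yl]ethyl}-3-methylocta-1,7-dien-4-one | C=C(CO[Si](C)(C)C(C)(C)C)CCC(=O)[C@](C)(C=C)CC[C@H]1OC1(C)C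
F4 | step 8 | (2S)-4-({[tert-butyl(dimethyl)silyl]oxy}methyl)-2-{2-[(2R)-3,3-dimethyloxiran-2-yl]ethyl}-2-methylcyclohex-3-en-1-one | CC1(C)O[C@@H]1CC[C@@]1(C)C=C(CO[Si](C)(C)C(C)(C)C)CCC1=O
F5 | step 8 | (2S)-2-{2-[(2R)-3,3-dimethyloxiran-2-yl]ethyl}-4-(hydroxymethyl)-2-methylcyclohex-3-en-1-one | CC1(C)O[C@@H]1CC[C@@]1(C)C=C(CO)CCC1=O
F6 | step 12 | (1R,2S)-2-{2-[(2R)-3,3-dimethyloxiran-2-yl]ethyl}-2-methyl-4-[(E)-2-(4,4,5,5-tetramethyl-1,3,2-dioxaborolan-2-yl)ethenyl]cyclohex-3-en-1-ol | CC1(C)O[C@@H]1CC[C@@]1(C)C=C(/C=C/B2OC(C)(C)C(C)(C)O2)CC[C@H]1O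
F7 | step 6 | allyl (4S)-4-({[tert-butyl(dimethyl)silyl]oxy}methyl)-6-[(2R)-3,3-dimethyloxiran-2-yl]-4-methyl-3-oxohexanoate | C=CCOC(=O)CC(=O)[C@](C)(CO[Si](C)(C)C(C)(C)C)CC[C@H]1OC1(C)C
F8 | step 6 | allyl (4S)-6-[(2R)-3,3-dimethyloxiran-2-yl]-4-(hydroxymethyl)-4-methyl-3-oxohexanoate | C=CCOC(=O)CC(=O)[C@](C)(CO)CC[C@H]1OC1(C)C
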